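Late in these flasks the thing to watch is the target itself, which free catalyst turns on into over-reaction product.

all flasks: substrate 0.0010 M; precatalyst 5.0 µM; time 50 s

| charge | remark | temperature |
|---|---|---|
| epsilon | at 80 °C until 40 s, from then on at 140 °C |  |
| theta |  | 110 °C |
| gamma |  | 140 °C |
| alpha |  | 80 °C |

    precatalyst ⇌ free catalyst (K1 = 1.1, k1 = 0.445 s⁻¹, Ea1 = 82.0 kJ mol⁻¹, ΔH1 = −16.0 kJ mol⁻¹)
    free catalyst + target → free catalyst + over-reaction product (k2 = 9510 M⁻¹ s⁻¹, Ea2 = 30.0 kJ mol⁻¹)
    substrate + free catalyst → catalyst intermediate A (k3 = 3.26 × 10⁶ M⁻¹ s⁻¹, Ea3 = 8.00 kJ mol⁻¹)
    catalyst intermediate A ⇌ catalyst intermediate B (K4 = 0.955, k4 = 479 s⁻¹, Ea4 = 76.0 kJ mol⁻¹, ΔH4 = −51.0 kJ mol⁻¹)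
    catalyst intermediate B → free catalyst + target (k5 = 82.2 s⁻¹, Ea5 = 81.0 kJ mol⁻¹)
    (constants at 80 °C)

* the flask that comes out highest in amount of target, in percent of the substrate charged, or "all alike" when all lie within 1.5 percentage points (epsilon / theta / gamma / alpha / all alike)
* target at the end, in percent of the substrate charged, epsilon
* target at the end, in percent of the substrate charged, theta
* target at the end, in percent of the substrate charged, gamma
* target at the end, in percent of the substrate charged, alpha

- the list of constants is for 80 °C, to be carried to other temperatures by the activation energies and enthalpies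

Two numbers seem not to go together. On equal free catalyst, binding of substrate outruns over-reaction of target by the selectivity factor 343, so the target looks safe. Yet the equilibrium with precatalyst keeps 52.4% of the catalyst free at 80 °C, and over-reaction is then pseudo-first-order in target at 0.0249 s⁻¹. This over-reaction constant times the equilibrium free catalyst is the loss rate, and the fraction of target falls as its exponential. Over 50 s it would leave 28.8%.

The selectivity factor counts while substrate stands, and that is the way out. Binding at the full charge runs at 3260 s⁻¹ per free catalyst against a turnover of 37.0 s⁻¹ through the two intermediates, so we count the catalyst as held in the round and the loss clock as stopped. The round needs 200 turnovers per catalyst, and release of precatalyst costs about 2.25 s more, so by our reckoning substrate lasts 7.65 s at 80 °C. This lag is the correction, and it gives alpha 34.8%.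

At 140 °C the over-reaction constant grows 4.4 times, while the equilibrium constant shrinks to 0.499, leaving 33.3% free, so the loss rate is 0.0698 s⁻¹. That gives epsilon 22.2%, and gamma 3.06% with no lag counted. We leave theta unreckoned and commit to alpha as highest.

The forecast also names alpha, with 33.6% for alpha (30% to 37%), 21.4% for epsilon (19% to 24%), 11.5% for theta (10% to 13.5%) and 3% for gamma (2.3% to 3.8%). Its ground is that “the yield is set by how long the target then sits with free catalyst”. For alpha our figure stands higher than its figure.

The simulation gives alpha highest, with alpha 34.0%, epsilon 21.7%, theta 11.8% and gamma 3.23%, each inside the forecast's range.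

In epsilon, still at 80 °C at 4.71 s, the half-life of substrate by binding reads 2.2 s, shorter than the 27.8 s the loss rate gives target. The forecast's order goes wrong if a run shows target falling no faster when hot than when cold, where we reckon 2.80 times faster.

For the neighbour of epsilon charged with 1.2 × 10⁻⁶ M of precatalyst, we reckon both loss rates smaller in proportion to the charge and substrate lasting 24.7 s, so the loss rates leave 77.2%. The computed flask ends at 76.9% of target.

The numbers of this flask were set for the occasion; the result is computed.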